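**Strategy.** The cyclobutane is centrosymmetric: ring carbons C1 and C3 carry the 4-hydroxyphenyl rings, C2 and C4 carry C6 of the 4-methoxy-2-pyranone rings. The C1-aryl/C2-pyranonyl pair lies on one face, the C3-aryl/C4-pyranonyl pair on the other. This is the head-to-tail dimer pattern of one E-styrylpyranone. The route therefore makes 6-[(E)-4-hydroxystyryl]-4-methoxy-2-pyranone by a vinylogous aldol condensation and a deprotection, then irradiates its crystals. One topochemical [2+2] photocycloaddition between antiparallel-stacked molecules should form the C1–C2 and C3–C4 bonds together, closing the four-membered ring and setting all four stereocentres.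

Key step: step 3

Assumption: 4-methoxy-6-methyl-2H-pyran-2-one and 4-(methoxymethoxy)benzaldehyde are taken as catalogue compounds. The target has an inversion centre and is achiral, so only relative configuration has to be controlled.

Step 1
Reactants: 1 4-methoxy-6-methyl-2H-pyran-2-one; 2 4-(methoxymethoxy)benzaldehyde
Product: 4 4-methoxy-6-[(E)-2-[4-(methoxymethoxy)phenyl]ethenyl]-2H-pyran-2-one, via aldol adduct 3 (not isolated)
Conditions: Mg(OMe)2 (2 equiv), MeOH, reflux; then 1 M HCl, 0 °C
Reagents that add atoms: none
Why: Vinylogous aldol condensation, in which Mg(OMe)2 reversibly deprotonates the C6 methyl group of 1 (vinylogous to the lactone carbonyl), the magnesium trienolate adds to aldehyde 2 to give aldol 3, and E1cB loss of water should give the fully conjugated alkene in its thermodynamically favoured E geometry, the MOM acetal being stable to base.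

Step 2
Reactants: 4 4-methoxy-6-[(E)-2-[4-(methoxymethoxy)phenyl]ethenyl]-2H-pyran-2-one
Product: 5 6-[(E)-2-(4-hydroxyphenyl)ethenyl]-4-methoxy-2H-pyran-2-one
Conditions: HCl (1 M), MeOH/THF, 45 °C, exclusion of light
Reagents that add atoms: none
Why: Acid-catalysed acetal exchange (MOM cleavage) should free the phenol, while the 4-methoxy-2-pyranone (a vinylogous methyl ester whose exchange with methanol is degenerate) and the acceptor-substituted E alkene should survive dilute acid, and darkness prevents solution-phase E/Z photoisomerization.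

Step 3
Reactants: 5 6-[(E)-2-(4-hydroxyphenyl)ethenyl]-4-methoxy-2H-pyran-2-one (two molecules)
Product: 6 (1α,2α,3β,4β)-1,3-bis(4-hydroxyphenyl)-2,4-bis(4-methoxy-2-oxo-2H-pyran-6-yl)cyclobutane (centrosymmetric head-to-tail dimer, the target)
Conditions: crystals of 5 (from MeOH, grown in the dark), ground and spread as a thin layer between Pyrex plates, hν (365 nm), no solvent, rt, periodic remixing
Reagents that add atoms: none
Why: Excitation of the styrylpyranone chromophore of one lattice molecule is followed by a [π2s+π2s] photocycloaddition with the ground-state alkene of its inversion-related neighbour, so that the ArCH carbon of each molecule bonds to the pyranonyl-CH carbon of the other and both new bonds (C1–C2 and C3–C4) form in one photochemical event. The closest known reaction type is the topochemical head-to-tail photodimerization of crystalline E-cinnamic acids and E-styryl heteroarenes, which needs parallel C=C bonds within about 4.2 Å. The four-membered ring closes by intermolecular [2+2] cycloaddition, suprafacial on both alkenes. At C1–C4 the E geometry of each monomer fixes aryl and pyranonyl trans on the two inherited bonds (C2–C3 and C4–C1), and the antiparallel stacking about an inversion centre fixes the relation between the halves (C1-aryl cis to C2-pyranonyl, C3-aryl cis to C4-pyranonyl, the two aryl rings trans across the ring), which gives the single achiral centrosymmetric isomer. The step needs head-to-tail instead of head-to-head pairing, reaction at the exocyclic alkene instead of a pyranone ring C=C bond, and no E/Z isomerization; donor–acceptor stacking of the electron-rich hydroxyphenyl ring over the electron-poor pyranone, phenol-to-lactone-carbonyl hydrogen bonds and the rigid lattice should secure these. Light of 365 nm is absorbed by 5 but not by 6, which lacks the styryl chromophore, so cycloreversion should not compete.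

**Compound list**

1 | 4-methoxy-6-methyl-2H-pyran-2-one | COc1cc(=O)oc(C)c1 | starting material
2 | 4-(methoxymethoxy)benzaldehyde | COCOc1ccc(C=O)cc1 | starting material
3 | rac-6-[2-hydroxy-2-[4-(methoxymethoxy)phenyl]ethyl]-4-methoxy-2H-pyran-2-one (aldol adduct, racemic, not isolated) | COCOc1ccc(C(O)Cc2cc(OC)cc(=O)o2)cc1 | intermediate
4 | 4-methoxy-6-[(E)-2-[4-(methoxymethoxy)phenyl]ethenyl]-2H-pyran-2-one | COCOc1ccc(/C=C/c2cc(OC)cc(=O)o2)cc1 | intermediate
5 | 6-[(E)-2-(4-hydroxyphenyl)ethenyl]-4-methoxy-2H-pyran-2-one | Oc1ccc(/C=C/c2cc(OC)cc(=O)o2)cc1 | intermediate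
6 | (1α,2α,3β,4β)-1,3-bis(4-hydroxyphenyl)-2,4-bis(4-methoxy-2-oxo-2H-pyran-6-yl)cyclobutane (aryl at C1 and pyranonyl at C2 on one face, aryl at C3 and pyranonyl at C4 on the other; achiral) | COc1cc(=O)oc([C@H]2[C@H](c3ccc(O)cc3)[C@H](c3cc(OC)cc(=O)o3)[C@H]2c2ccc(O)cc2)c1 | target

**Totals.** Total step count: 3. Longest linear sequence: 3 steps (1 + 2 → 4 → 5 → 6).

**Steps most likely to fail, with fallbacks**

Step 3 (key step). The crystal packing of 5 may hold the alkenes too far apart, or parallel instead of antiparallel. Then no reaction, head-to-head pairing, cycloaddition across a pyranone ring C=C bond, or E/Z isomerization at lattice defects could take over. The fallback moves the head-to-tail photodimerization to the cinnamic acid stage, where this packing is well documented, and builds both pyranone rings afterwards. It sets out from 2 and returns at 6.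
- Knoevenagel–Doebner condensation of 2 with malonic acid (pyridine, cat. piperidine, 90 °C) should give (E)-3-[4-(methoxymethoxy)phenyl]prop-2-enoic acid F1.
- Aqueous HCl in THF should free (E)-3-(4-hydroxyphenyl)prop-2-enoic acid F2, which is also a catalogue compound.
- Irradiation of crystalline F2 (hν above 300 nm, rt) should give (1α,2α,3β,4β)-2,4-bis(4-hydroxyphenyl)cyclobutane-1,3-dicarboxylic acid F3.
- Fischer esterification (MeOH, H2SO4, reflux) should give dimethyl (1α,2α,3β,4β)-2,4-bis(4-hydroxyphenyl)cyclobutane-1,3-dicarboxylate F4.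
- Chloromethyl methyl ether with iPr2NEt in CH2Cl2 should give dimethyl (1α,2α,3β,4β)-2,4-bis[4-(methoxymethoxy)phenyl]cyclobutane-1,3-dicarboxylate F5.
- Double Claisen acylation of the dianion of methyl acetoacetate (NaH, then n-BuLi, THF, 0 °C, excess) by F5 should give the bis(methyl 3,5-dioxopentanoate) F6, in which each ring carbonyl is the C5 ketone.
- DBU in refluxing toluene should lactonize both chains to the bis(4-hydroxy-2-pyranone) F7.
- Me2SO4 with K2CO3 in acetone should O-methylate both 4-hydroxy groups to the bis(methoxymethyl ether) of the target F8.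
- HCl in MeOH as in step 2 should then give 6.
- The acyl-bearing ring carbons are epimerizable in F5 to F7. With the two aryl groups fixed trans across the ring, the arrangement of 6 is the more stable of the two possible ones, so any base equilibration should converge on it.

Step 1. Condensation may stay incomplete, or methoxide may open the pyranone ring on prolonged heating. The fallback replaces the aldol condensation by an olefination. It sets out from 1 and returns at 4.
- Radical bromination of 1 (NBS, AIBN, PhCF3, reflux) should give 6-(bromomethyl)-4-methoxy-2H-pyran-2-one F9.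
- Arbuzov reaction with P(OEt)3 (neat, 120 °C) should give diethyl [(4-methoxy-2-oxo-2H-pyran-6-yl)methyl]phosphonate F10.
- Horner–Wadsworth–Emmons olefination of 2 with F10 (NaH, THF, 0 °C to rt) should give 4 with E selectivity.

Step 2. Under acid, MOM cleavage may be accompanied by loss of the pyranone 4-O-methyl group (hydrolysis of the vinylogous ester) or by solvent addition to the electron-rich styryl alkene. The fallback uses silyl protection and fluoride deprotection, so no acid is needed. It sets out from 1 and returns at 5.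
- The lithium trienolate of 1 (LiN(SiMe3)2, THF, −78 °C) should add to catalogue 4-(tert-butyldimethylsilyloxy)benzaldehyde to give rac-6-[2-[4-(tert-butyldimethylsilyloxy)phenyl]-2-hydroxyethyl]-4-methoxy-2H-pyran-2-one F11.
- Mesylation and elimination (MsCl, Et3N, then DBU, CH2Cl2, 0 °C to rt) should give 6-[(E)-2-[4-(tert-butyldimethylsilyloxy)phenyl]ethenyl]-4-methoxy-2H-pyran-2-one F12.
- Bu4NF buffered with AcOH in THF at 0 °C should then give 5.

**Further compounds**

F1 | step 3 | (E)-3-[4-(methoxymethoxy)phenyl]prop-2-enoic acid | COCOc1ccc(/C=C/C(=O)O)cc1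
F2 | step 3 | (E)-3-(4-hydroxyphenyl)prop-2-enoic acid | OC(=O)/C=C/c1ccc(O)cc1
F3 | step 3 | (1α,2α,3β,4β)-2,4-bis(4-hydroxyphenyl)cyclobutane-1,3-dicarboxylic acid | OC(=O)[C@H]1[C@H](c2ccc(O)cc2)[C@H](C(=O)O)[C@H]1c1ccc(O)cc1
F4 | step 3 | dimethyl (1α,2α,3β,4β)-2,4-bis(4-hydroxyphenyl)cyclobutane-1,3-dicarboxylate | COC(=O)[C@H]1[C@H](c2ccc(O)cc2)[C@H](C(=O)OC)[C@H]1c1ccc(O)cc1
F5 | step 3 | dimethyl (1α,2α,3β,4β)-2,4-bis[4-(methoxymethoxy)phenyl]cyclobutane-1,3-dicarboxylate | COC(=O)[C@H]1[C@H](c2ccc(OCOC)cc2)[C@H](C(=O)OC)[C@H]1c1ccc(OCOC)cc1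
F6 | step 3 | dimethyl 5,5'-[(1α,2α,3β,4β)-2,4-bis[4-(methoxymethoxy)phenyl]cyclobutane-1,3-diyl]bis(3,5-dioxopentanoate) | COC(=O)CC(=O)CC(=O)[C@H]1[C@H](c2ccc(OCOC)cc2)[C@H](C(=O)CC(=O)CC(=O)OC)[C@H]1c1ccc(OCOC)cc1
F7 | step 3 | (1α,2α,3β,4β)-2,4-bis(4-hydroxy-2-oxo-2H-pyran-6-yl)-1,3-bis[4-(methoxymethoxy)phenyl]cyclobutane | Oc1cc(=O)oc([C@H]2[C@H](c3ccc(OCOC)cc3)[C@H](c3cc(O)cc(=O)o3)[C@H]2c2ccc(OCOC)cc2)c1
F8 | step 3 | (1α,2α,3β,4β)-2,4-bis(4-methoxy-2-oxo-2H-pyran-6-yl)-1,3-bis[4-(methoxymethoxy)phenyl]cyclobutane | COc1cc(=O)oc([C@H]2[C@H](c3ccc(OCOC)cc3)[C@H](c3cc(OC)cc(=O)o3)[C@H]2c2ccc(OCOC)cc2)c1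
F9 | step 1 | 6-(bromomethyl)-4-methoxy-2H-pyran-2-one | COc1cc(=O)oc(CBr)c1
F10 | step 1 | diethyl [(4-methoxy-2-oxo-2H-pyran-6-yl)methyl]phosphonate | CCOP(=O)(Cc1cc(OC)cc(=O)o1)OCC
F11 | step 2 | rac-6-[2-[4-(tert-butyldimethylsilyloxy)phenyl]-2-hydroxyethyl]-4-methoxy-2H-pyran-2-one | COc1cc(=O)oc(CC(O)c2ccc(O[Si](C)(C)C(C)(C)C)cc2)c1
F12 | step 2 | 6-[(E)-2-[4-(tert-butyldimethylsilyloxy)phenyl]ethenyl]-4-methoxy-2H-pyran-2-one | COc1cc(=O)oc(/C=C/c2ccc(O[Si](C)(C)C(C)(C)C)cc2)c1
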